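It is tempting to rank these flasks by the ratio of the charges, 1.02 for Sunday's and 2.67 for Monday's, yet that ratio does not say how many first end groups stand free beside the links.

| flask | first end groups | second end groups | one-sided end groups | remark | time |
|---|---|---|---|---|---|
| north-west | 10 mM | 6.2 mM | 0.20 mM | run made earlier |  |
| west | 10 mM | 33 mM | 0.20 mM | run made earlier |  |
| north-east | 14 mM | 10.2 mM | 0.20 mM | run made earlier |  |
| Sunday's | 10 mM | 10.2 mM | 0.200 mM |  | 50 h |
| Monday's | 15 mM | 40.0 mM | 0.200 mM |  | 50 h |

| run | time / h | links / % | capped ends / % |
|---|---|---|---|
| north-west | 3.00 | 26 | 2 |
| north-west | 6.00 | 27 | 1 |
| north-west | 15.0 | 26 | 2 |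
| north-west | 40.0 | 20 | 1 |
| west | 4.00 | 71 | 1 |
| west | 12.0 | 66 | 1 |
| west | 25.0 | 60 | 2 |
| west | 40.0 | 56 | 1 |
| north-east | 4.00 | 36 | 2 |
| north-east | 12.0 | 33 | 1 |
| north-east | 25.0 | 29 | 5 |
| north-east | 40.0 | 24 | 1 |

(each reading ± 1.5 percentage points)

- percentages count the first end groups that a species holds: one side product counts as two
- the numbers in the tables scatter with a standard deviation of 1.5 percentage points

- which one finishes higher in share of links in all that became links or capped ends or over-reaction product or side product ("neither" within 2 percentage points) (Sunday's / Monday's / neither)
- share of links in all that became links or capped ends or over-reaction product or side product, Sunday's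
- share of links in all that became links or capped ends or over-reaction product or side product, Monday's

The first readings already sit near their highest, so I treat the link step as a pre-equilibrium. The first west reading, with other products set aside, gives K, links over free first end groups times free second end groups, as 0.0979 mM⁻¹. Applied to the north-west recipe, this K gives 25.7% links, and that run first reads 26%, a check, since K came from the west run.

By hand, more second end groups should pull first end groups into links, and they do: with equal first charges, the west run first reads 71% and the north-west run 26%. More first end groups should raise what stands free. Taking links and capped ends as the bound forms, the north-east run has 8.68 mM free at its first sample and the west run 2.80 mM, though their second charges differ as well. Time should cost links, and it does. By 40.0 h the north-east run keeps 66.7% of its first links and the west run 78.9%. The run with more free first end groups keeps less, so, as a working guess from two runs whose charges both differ, I take free first end groups as what costs links. The one-sided end groups can cap 2.00% of Sunday's charge, a small item.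

For Sunday's, before the slow losses, I reckon a free fraction of 60.2%, which makes 6.02 mM. This free load, free fraction times charge, is what I carry. Monday's has fraction 25.7% and load 3.85 mM, less than Sunday's, so I expect Monday's to finish higher.

The forecast says Monday's, with 45% for Sunday's and 60% for Monday's, starting from this: “The early points in all three runs fit a fast reversible link formation”.

    first end groups + one-sided end groups → capped ends (k = 35.0 M⁻¹ min⁻¹)
    first end groups + second end groups ⇌ links (K = 120 M⁻¹, k = 0.560 M⁻¹ min⁻¹)
    first end groups + links → side product (k = 0.0230 M⁻¹ min⁻¹)
    second end groups + links → over-reaction product (k = 0.00200 M⁻¹ min⁻¹)

The flasks give 52.7% for Sunday's and 58.5% for Monday's, so the ranking holds, and the forecast's Sunday figure lies 7.7 points low. The neighbour is Monday's flask with 38 mM of first end groups. Its charge ratio of 1.05 stands close to Sunday's, but its free fraction, reckoned the same way before the slow losses, of 37.9% makes a load of 14.4 mM, higher than either. After 50.0 h that flask holds 51.7% as side product and 28.9% as links, and its share of links is 33.9%.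

All runs stem from a simulated flask on assumed constants; the scatter is artificial.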